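**Strategy.** Everything rests on cutting the 2,2-dimethylpyran ring of the chromene at O1–C2 and C3=C4, which leads back to a salicylaldehyde and 2-methylprop-1-enylboronic acid. A Petasis borono-Mannich, amine-loss and oxa-6π electrocyclization cascade forges both bonds in one operation. It exploits that C4 is a lone CH on ring B ortho to the pyran oxygen and that C3–C2(CH3)2 is an isobutenyl unit. The precursor is a 5-acetylsalicylaldehyde whose second catechol oxygen is capped as a 1,1-dimethylallyl ether, which later delivers the prenyl group by Claisen rearrangement. The acetyl group is then grown into the (2S)-flavan by aldol condensation, asymmetric transfer hydrogenation and Mitsunobu ring closure.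

Key step: step 3

Remark: chromene atoms are numbered O1, C2, C3, C4, C4a, C5 to C8, C8a; ring B is the benzene ring of the chromene and ring A that of the chroman; tert-butyl 2-methylbut-3-en-2-yl carbonate and 2-methylprop-1-enylboronic acid are taken as purchasable reagents.

**Step 1**
Reactants: 1 3,4-dihydroxyacetophenone
Product: 3 1-[4-hydroxy-3-(2-methylbut-3-en-2-yloxy)phenyl]ethanone, via disodium 4-acetylbenzene-1,2-diolate 2 (not isolated)
Conditions: NaH (2.05 equiv), DMSO/THF, 0 °C to rt; then Pd(PPh3)4 (3 mol%), tert-butyl 2-methylbut-3-en-2-yl carbonate (1.0 equiv), 0 °C to rt; AcOH quench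
Reagents that add atoms: tert-butyl 2-methylbut-3-en-2-yl carbonate, C=CC(C)(C)OC(=O)OC(C)(C)C
Why: Tsuji–Trost O-allylation (reverse prenylation) of a catecholate dianion: in 2 the 3-oxide is not conjugated with the acetyl group and is the more nucleophilic oxygen, so it should attack the (1,1-dimethylallyl)palladium cation at its tertiary terminus while the 4-oxide, stabilized as a vinylogous carboxylate, stays free.

**Step 2**
Reactants: 3 1-[4-hydroxy-3-(2-methylbut-3-en-2-yloxy)phenyl]ethanone
Product: 5 5-acetyl-2-hydroxy-3-(2-methylbut-3-en-2-yloxy)benzaldehyde, via hydroxymethyl phenol 4 (not isolated)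
Conditions: MgCl2 (anhydrous), Et3N, (CH2O)n, MeCN, 70 °C; cold 0.5 M HCl work-up
Reagents that add atoms: formaldehyde (from paraformaldehyde), C=O
Why: Casnati–Skattebøl ortho-formylation: the magnesium phenoxide delivers formaldehyde to C5, the only free carbon ortho to the hydroxyl, and the salicyl alkoxide 4 is oxidized to the aldehyde by hydride transfer to a second formaldehyde.

**Step 3**
Reactants: 5 5-acetyl-2-hydroxy-3-(2-methylbut-3-en-2-yloxy)benzaldehyde
Product: 8 1-[2,2-dimethyl-8-(2-methylbut-3-en-2-yloxy)-2H-chromen-6-yl]ethanone, via Petasis allylic amine 6 (not isolated), via ortho-quinone methide 7 (not isolated)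
Conditions: 2-methylprop-1-enylboronic acid (1.5 equiv), Bn2NH (0.4 equiv), 1,4-dioxane, 80 °C
Reagents that add atoms: 2-methylprop-1-enylboronic acid, CC(C)=CB(O)O
Why: Dibenzylamine condenses with the aldehyde to an iminium ion while the neighbouring phenol binds the boronic acid as a tetracoordinate boronate, so the 2-methylprop-1-enyl group is delivered intramolecularly to the iminium carbon (Petasis borono-Mannich reaction) and makes the C4–C3 bond in amine 6. On heating, 6 should expel dibenzylamine with help from the phenol to give the ortho-quinone methide 7, whose dienone undergoes a thermal oxa-6π electrocyclization that makes the O1–C2 bond and restores aromaticity, the amine being released to turn over. The closest known reaction type is the amine-catalysed conversion of salicylaldehydes and alkenylboronic acids into 2H-chromenes. The pyran ring closes by disrotatory 6π electrocyclization of the (Z)-dienone and not by a polar cyclization, and no stereocenter is formed because C2 carries two methyl groups. The step needs site selectivity for the hydroxyl ortho to the formyl group and chemoselectivity against the ketone: only that hydroxyl can both deliver boron and close a six-membered ring, the second catechol oxygen is capped as the tertiary allyl ether so that no catechol boronate can sequester the reagent, and the aryl methyl ketone does not condense with the hindered amine. The temperature is held at 80 °C so that the 1,1-dimethylallyl ether does not yet rearrange.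

**Step 4**
Reactants: 9 2,4-dihydroxybenzaldehyde
Product: 10 2-hydroxy-4-(prop-2-enyloxy)benzaldehyde
Conditions: allyl bromide (1.05 equiv), K2CO3 (1.0 equiv), acetone, 50 °C
Reagents that add atoms: allyl bromide, C=CCBr
Why: Williamson etherification: the 2-hydroxyl is tied up in a hydrogen bond to the formyl group, so one equivalent of base and allyl bromide should alkylate the more acidic, free 4-hydroxyl.

**Step 5**
Reactants: 8 1-[2,2-dimethyl-8-(2-methylbut-3-en-2-yloxy)-2H-chromen-6-yl]ethanone; 10 2-hydroxy-4-(prop-2-enyloxy)benzaldehyde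
Product: 11 (2E)-1-[2,2-dimethyl-8-(2-methylbut-3-en-2-yloxy)-2H-chromen-6-yl]-3-[2-hydroxy-4-(prop-2-enyloxy)phenyl]prop-2-en-1-one
Conditions: KOH (50% aq., 5 equiv), EtOH, 0 °C to rt; AcOH to pH 6
Reagents that add atoms: none
Why: Claisen–Schmidt aldol condensation: 8 has a single enolizable position and 10 has no α-hydrogen, and E1cB loss of water from the aldol should give the (E)-enone.

**Step 6**
Reactants: 11 (2E)-1-[2,2-dimethyl-8-(2-methylbut-3-en-2-yloxy)-2H-chromen-6-yl]-3-[2-hydroxy-4-(prop-2-enyloxy)phenyl]prop-2-en-1-one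
Product: 13 (1R)-1-[2,2-dimethyl-8-(2-methylbut-3-en-2-yloxy)-2H-chromen-6-yl]-3-[2-hydroxy-4-(prop-2-enyloxy)phenyl]propan-1-ol, via saturated ketone 12 (not isolated)
Conditions: RuCl(p-cymene)[(R,R)-TsDPEN] (2 mol%), HCO2Na, MeOH/H2O (degassed), 50 °C
Reagents that add atoms: none
Why: Noyori–Ikariya asymmetric transfer hydrogenation in cascade: the ruthenium hydride first reduces the enone C=C by conjugate hydride transfer to 12 and then the aryl ketone through the outer-sphere six-membered transition state, the (R,R)-ligand directing hydride to the Si face to set the (1R)-carbinol, while the isolated alkenes are not touched.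

**Step 7**
Reactants: 13 (1R)-1-[2,2-dimethyl-8-(2-methylbut-3-en-2-yloxy)-2H-chromen-6-yl]-3-[2-hydroxy-4-(prop-2-enyloxy)phenyl]propan-1-ol
Product: 14 (2S)-2-[2,2-dimethyl-8-(2-methylbut-3-en-2-yloxy)-2H-chromen-6-yl]-7-(prop-2-enyloxy)-3,4-dihydro-2H-chromene
Conditions: PPh3, DIAD, THF, 0 °C
Reagents that add atoms: none
Why: Intramolecular Mitsunobu reaction: the phenol displaces the alkoxyphosphonium group in a 6-exo-tet SN2 process with inversion, converting the (1R)-carbinol into the (2S)-chroman stereocenter.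

**Step 8**
Reactants: 14 (2S)-2-[2,2-dimethyl-8-(2-methylbut-3-en-2-yloxy)-2H-chromen-6-yl]-7-(prop-2-enyloxy)-3,4-dihydro-2H-chromene
Product: 16 2,2-dimethyl-7-(3-methylbut-2-enyl)-6-[(2S)-7-(prop-2-enyloxy)-3,4-dihydro-2H-chromen-2-yl]-2H-chromen-8-ol, via cyclohexadienone 15 (not isolated)
Conditions: PhMe (degassed), 120 °C, sealed tube
Reagents that add atoms: none
Why: Aromatic Claisen rearrangement: the [3,3]-shift of the tertiary allyl aryl ether can only go to C7 because the other ortho carbon C8a is blocked, the dienone 15 tautomerizes to the phenol, the primary allyl ether of ring A needs a much higher temperature, and the C2 stereocenter of the chroman is not involved.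

**Step 9**
Reactants: 16 2,2-dimethyl-7-(3-methylbut-2-enyl)-6-[(2S)-7-(prop-2-enyloxy)-3,4-dihydro-2H-chromen-2-yl]-2H-chromen-8-ol
Product: 17 kazinol B, (2S)-2-[8-hydroxy-2,2-dimethyl-7-(3-methylbut-2-enyl)-2H-chromen-6-yl]-3,4-dihydro-2H-chromen-7-ol
Conditions: Pd(PPh3)4 (5 mol%), morpholine (5 equiv), THF, rt
Reagents that add atoms: none
Why: Tsuji–Trost deallylation: zerovalent palladium ionizes the aryl allyl ether and morpholine captures the allyl cation, while the prenyl and chromene alkenes and the stereocenter are untouched.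

**Compound list**
1 | 3,4-dihydroxyacetophenone | CC(=O)c1ccc(O)c(O)c1 | starting material
2 | disodium 4-acetylbenzene-1,2-diolate | CC(=O)c1ccc([O-])c([O-])c1.[Na+].[Na+] | intermediate
3 | 1-[4-hydroxy-3-(2-methylbut-3-en-2-yloxy)phenyl]ethanone | CC(=O)c1ccc(O)c(OC(C)(C)C=C)c1 | intermediate
4 | 1-[4-hydroxy-3-(hydroxymethyl)-5-(2-methylbut-3-en-2-yloxy)phenyl]ethanone (present as its magnesium alkoxide) | CC(=O)c1cc(CO)c(O)c(OC(C)(C)C=C)c1 | intermediate
5 | 5-acetyl-2-hydroxy-3-(2-methylbut-3-en-2-yloxy)benzaldehyde | CC(=O)c1cc(C=O)c(O)c(OC(C)(C)C=C)c1 | intermediate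
6 | 1-{3-[1-(dibenzylamino)-3-methylbut-2-enyl]-4-hydroxy-5-(2-methylbut-3-en-2-yloxy)phenyl}ethanone (racemic) | CC(=O)c1cc(C(C=C(C)C)N(Cc2ccccc2)Cc2ccccc2)c(O)c(OC(C)(C)C=C)c1 | intermediate
7 | 4-acetyl-2-(2-methylbut-3-en-2-yloxy)-6-(3-methylbut-2-enylidene)cyclohexa-2,4-dien-1-one | CC(=O)C1=CC(=CC=C(C)C)C(=O)C(OC(C)(C)C=C)=C1 | intermediate
8 | 1-[2,2-dimethyl-8-(2-methylbut-3-en-2-yloxy)-2H-chromen-6-yl]ethanone | CC(=O)c1cc2c(c(OC(C)(C)C=C)c1)OC(C)(C)C=C2 | intermediate
9 | 2,4-dihydroxybenzaldehyde | O=Cc1ccc(O)cc1O | starting material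
10 | 2-hydroxy-4-(prop-2-enyloxy)benzaldehyde | O=Cc1ccc(OCC=C)cc1O | intermediate
11 | (2E)-1-[2,2-dimethyl-8-(2-methylbut-3-en-2-yloxy)-2H-chromen-6-yl]-3-[2-hydroxy-4-(prop-2-enyloxy)phenyl]prop-2-en-1-one | O=C(/C=C/c1ccc(OCC=C)cc1O)c1cc2c(c(OC(C)(C)C=C)c1)OC(C)(C)C=C2 | intermediate
12 | 1-[2,2-dimethyl-8-(2-methylbut-3-en-2-yloxy)-2H-chromen-6-yl]-3-[2-hydroxy-4-(prop-2-enyloxy)phenyl]propan-1-one | O=C(CCc1ccc(OCC=C)cc1O)c1cc2c(c(OC(C)(C)C=C)c1)OC(C)(C)C=C2 | intermediate
13 | (1R)-1-[2,2-dimethyl-8-(2-methylbut-3-en-2-yloxy)-2H-chromen-6-yl]-3-[2-hydroxy-4-(prop-2-enyloxy)phenyl]propan-1-ol | O[C@H](CCc1ccc(OCC=C)cc1O)c1cc2c(c(OC(C)(C)C=C)c1)OC(C)(C)C=C2 | intermediate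
14 | (2S)-2-[2,2-dimethyl-8-(2-methylbut-3-en-2-yloxy)-2H-chromen-6-yl]-7-(prop-2-enyloxy)-3,4-dihydro-2H-chromene | c1c([C@@H]2CCc3ccc(OCC=C)cc3O2)cc2c(c1OC(C)(C)C=C)OC(C)(C)C=C2 | intermediate
15 | 2,2-dimethyl-7-(3-methylbut-2-enyl)-6-[(2S)-7-(prop-2-enyloxy)-3,4-dihydro-2H-chromen-2-yl]-2H-chromen-8(7H)-one (C7 epimers) | CC(C)=CCC1C([C@@H]2CCc3ccc(OCC=C)cc3O2)=CC2=C(C1=O)OC(C)(C)C=C2 | intermediate
16 | 2,2-dimethyl-7-(3-methylbut-2-enyl)-6-[(2S)-7-(prop-2-enyloxy)-3,4-dihydro-2H-chromen-2-yl]-2H-chromen-8-ol | CC(C)=CCc1c([C@@H]2CCc3ccc(OCC=C)cc3O2)cc2c(c1O)OC(C)(C)C=C2 | intermediate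
17 | kazinol B, (2S)-2-[8-hydroxy-2,2-dimethyl-7-(3-methylbut-2-enyl)-2H-chromen-6-yl]-3,4-dihydro-2H-chromen-7-ol | CC(C)=CCc1c([C@@H]2CCc3ccc(O)cc3O2)cc2c(c1O)OC(C)(C)C=C2 | target

**Step count.** Total: 9 steps. Longest linear sequence: 8 steps (1, 2, 3, 5, 6, 7, 8, 9, from 3,4-dihydroxyacetophenone); step 4 is a one-step branch.

**Steps most likely to fail**

Step 1. The alkylation may fail to discriminate between the two oxygens of the dianion, the catecholate may bind palladium and stall turnover, or the tertiary ether may isomerize to the linear prenyl ether. The fallback sets out from 1 and comes back at 3 by protecting, alkylating and deprotecting. The more acidic 4-hydroxyl is first alkylated selectively with SEMCl and K2CO3 in acetone to give 1-[3-hydroxy-4-{[2-(trimethylsilyl)ethoxy]methoxy}phenyl]ethanone F1. The only remaining hydroxyl is then reverse-prenylated with tert-butyl 2-methylbut-3-en-2-yl carbonate and Pd(PPh3)4 in THF to give 1-[3-(2-methylbut-3-en-2-yloxy)-4-{[2-(trimethylsilyl)ethoxy]methoxy}phenyl]ethanone F2. TBAF in THF at 50 °C, followed by NH4Cl work-up, should remove the SEM group without acid and give 3.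

Step 3. Transfer of the β,β-disubstituted alkenyl group from boron may be slow, loss of the amine from the electron-poor phenol may be slow, or the allyl ether may rearrange prematurely at the temperature needed. The fallback sets out from 3 and comes back at 8, bypassing 5, and builds the pyran ring from the phenol oxygen and the free ortho carbon instead. O-Alkylation of 3 with 3-chloro-3-methylbut-1-yne, DBU and catalytic CuCl2 in MeCN at 0 °C gives 1-[3-(2-methylbut-3-en-2-yloxy)-4-(2-methylbut-3-yn-2-yloxy)phenyl]ethanone F3. Ph3PAuNTf2-catalysed 6-endo hydroarylation in CH2Cl2 at rt should then close the ring at the only free ortho carbon to give 8.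

Step 7. The benzylic alkoxyphosphonium ion, activated by the para oxygen of ring B, may ionize in part, which would erode the enantiopurity or lead to elimination to the styrene. The fallback sets out from 8 and comes back at 14; it keeps the carbinol C–O bond and forms the aryl–O bond instead, so the stereocenter is never substituted.
- Purchased 2-bromo-4-hydroxybenzaldehyde is allylated (allyl bromide, K2CO3, acetone) to 2-bromo-4-(prop-2-enyloxy)benzaldehyde F4.
- Aldol condensation of F4 with 8 (KOH, EtOH, then AcOH) gives (2E)-3-[2-bromo-4-(prop-2-enyloxy)phenyl]-1-[2,2-dimethyl-8-(2-methylbut-3-en-2-yloxy)-2H-chromen-6-yl]prop-2-en-1-one F5.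
- Transfer hydrogenation with RuCl(p-cymene)[(S,S)-TsDPEN] and HCO2Na passes through 3-[2-bromo-4-(prop-2-enyloxy)phenyl]-1-[2,2-dimethyl-8-(2-methylbut-3-en-2-yloxy)-2H-chromen-6-yl]propan-1-one F6 and should give (1S)-3-[2-bromo-4-(prop-2-enyloxy)phenyl]-1-[2,2-dimethyl-8-(2-methylbut-3-en-2-yloxy)-2H-chromen-6-yl]propan-1-ol F7.
- Intramolecular Ullmann etherification (CuI, 3,4,7,8-tetramethyl-1,10-phenanthroline, Cs2CO3, toluene, 90 °C) should close the chroman ring with retention at the carbinol carbon to give 14.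

**Further compounds**
F1 | step 1 | 1-[3-hydroxy-4-{[2-(trimethylsilyl)ethoxy]methoxy}phenyl]ethanone | CC(=O)c1ccc(OCOCC[Si](C)(C)C)c(O)c1
F2 | step 1 | 1-[3-(2-methylbut-3-en-2-yloxy)-4-{[2-(trimethylsilyl)ethoxy]methoxy}phenyl]ethanone | CC(=O)c1ccc(OCOCC[Si](C)(C)C)c(OC(C)(C)C=C)c1
F3 | step 3 | 1-[3-(2-methylbut-3-en-2-yloxy)-4-(2-methylbut-3-yn-2-yloxy)phenyl]ethanone | CC(=O)c1ccc(OC(C)(C)C#C)c(OC(C)(C)C=C)c1
F4 | step 7 | 2-bromo-4-(prop-2-enyloxy)benzaldehyde | O=Cc1ccc(OCC=C)cc1Br
F5 | step 7 | (2E)-3-[2-bromo-4-(prop-2-enyloxy)phenyl]-1-[2,2-dimethyl-8-(2-methylbut-3-en-2-yloxy)-2H-chromen-6-yl]prop-2-en-1-one | O=C(/C=C/c1ccc(OCC=C)cc1Br)c1cc2c(c(OC(C)(C)C=C)c1)OC(C)(C)C=C2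
F6 | step 7 | 3-[2-bromo-4-(prop-2-enyloxy)phenyl]-1-[2,2-dimethyl-8-(2-methylbut-3-en-2-yloxy)-2H-chromen-6-yl]propan-1-one | O=C(CCc1ccc(OCC=C)cc1Br)c1cc2c(c(OC(C)(C)C=C)c1)OC(C)(C)C=C2
F7 | step 7 | (1S)-3-[2-bromo-4-(prop-2-enyloxy)phenyl]-1-[2,2-dimethyl-8-(2-methylbut-3-en-2-yloxy)-2H-chromen-6-yl]propan-1-ol | O[C@@H](CCc1ccc(OCC=C)cc1Br)c1cc2c(c(OC(C)(C)C=C)c1)OC(C)(C)C=C2
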